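**Retrosynthetic overview**
- Last disconnection: the three O-methyl groups (two on ring B, one on the pyranone C4 oxygen) are removed at the end with BBr3.
- Key disconnection: ring A is cut at C5–C6 and C4a–C8a into a but-2-ynoyl unit and 1-methoxy-1,3-bis(trimethylsilyloxy)buta-1,3-diene, and ring C at O1–C2; both rings come from one cross-conjugated diynone, Ar–C≡C–CO–C≡C–CH3.
- Feature the strategy rests on: ring A holds the acyl carbon C4 on C4a, flanked by CH3 on C5 and oxygen on C8a, with the second oxygen on C7. This 2,4-dioxygenated 6-methylbenzoyl pattern is what a β-methyl ynone and an acetoacetate-derived diene give with the correct regiochemistry.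
- The diynone is cut at the aryl–alkyne bond (Sonogashira coupling of an aryl iodide with hexa-1,4-diyn-3-ol, then MnO2); the pyranone is cut to an arylacetyl chloride and a dioxinone dienolate.
- Ring order: ring B is bought, the pyranone is built in steps 3–5, ring A and then ring C form in one pot in step 11.

Key step: step 11

Assumption: the target is taken as the 4-hydroxy-2H-pyran-2-one tautomer drawn; it has no stereocentre, and the bond from C2 to ring B is taken as freely rotating.

**Route**

Step 1
Reactants: 1 3,5-dimethoxyphenylacetic acid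
Product: 2 2-(2-iodo-3,5-dimethoxyphenyl)acetic acid
Conditions: N-iodosuccinimide (1.05 equiv), CF3CO2H (0.1 equiv), MeCN, 0 → 20 °C, dark
Reagents that add atoms: N-iodosuccinimide, O=C1CCC(=O)N1I
Why: Electrophilic aromatic iodination should go to C2, which is ortho and para to the two methoxy groups and less crowded than C4 between them.

Step 2
Reactants: 2 2-(2-iodo-3,5-dimethoxyphenyl)acetic acid
Product: 3 2-(2-iodo-3,5-dimethoxyphenyl)acetyl chloride (used crude)
Conditions: (COCl)2 (1.5 equiv), DMF (cat), CH2Cl2, 0 → 20 °C, then evaporation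
Reagents that add atoms: oxalyl chloride, O=C(Cl)C(=O)Cl
Why: Acid chloride formation through the Vilsmeier-type chloroiminium species is standard and leaves the aryl iodide and the ethers untouched.

Step 3
Reactants: 3 2-(2-iodo-3,5-dimethoxyphenyl)acetyl chloride; 4 2,2,6-trimethyl-4H-1,3-dioxin-4-one
Product: 6 6-[3-(2-iodo-3,5-dimethoxyphenyl)-2-oxopropyl]-2,2-dimethyl-4H-1,3-dioxin-4-one, via lithium dienolate 5 (not isolated)
Conditions: 4 (2.2 equiv), LiN(SiMe3)2 (2.2 equiv), THF, −78 °C; then 3, −78 °C; 1 M HCl quench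
Reagents that add atoms: none
Why: Claisen-type C-acylation at the γ-carbon of the dioxinone dienolate is established for acid chlorides; the second equivalent of dienolate absorbs the acidic proton of the β-keto product, and the low temperature should suppress ketene formation from the arylacetyl chloride.

Step 4
Reactants: 6 6-[3-(2-iodo-3,5-dimethoxyphenyl)-2-oxopropyl]-2,2-dimethyl-4H-1,3-dioxin-4-one
Product: 8 4-hydroxy-6-[(2-iodo-3,5-dimethoxyphenyl)methyl]-2H-pyran-2-one, via acylketene 7 (not isolated)
Conditions: toluene, 110 °C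
Reagents that add atoms: none
Why: Thermal retro-[4+2] loss of acetone from the dioxinone gives an acylketene that the enol oxygen of the side-chain ketone should trap intramolecularly (acylketene lactonisation) to the 4-hydroxy-2-pyranone.

Step 5
Reactants: 8 4-hydroxy-6-[(2-iodo-3,5-dimethoxyphenyl)methyl]-2H-pyran-2-one
Product: 9 6-[(2-iodo-3,5-dimethoxyphenyl)methyl]-4-methoxy-2H-pyran-2-one
Conditions: Me2SO4 (1.2 equiv), K2CO3 (1.5 equiv), acetone, 56 °C
Reagents that add atoms: dimethyl sulfate, COS(=O)(=O)OC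
Why: O-alkylation of the vinylogous acid with dimethyl sulfate and carbonate is the standard way to 4-methoxy-2-pyranones, and K2CO3 is too weak to deprotonate the benzylic CH2.

Step 6
Reactants: 10 but-2-ynal
Product: 11 hexa-1,4-diyn-3-ol (racemic)
Conditions: HC≡CMgBr (1.1 equiv), THF, −78 → 0 °C; cold 1 M HCl quench
Reagents that add atoms: ethynylmagnesium bromide, C#C[Mg]Br
Why: Grignard 1,2-addition of an alkynyl nucleophile to an ynal is reliable, and the new carbinol centre is racemic and is oxidised away in step 8.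

Step 7
Reactants: 9 6-[(2-iodo-3,5-dimethoxyphenyl)methyl]-4-methoxy-2H-pyran-2-one; 11 hexa-1,4-diyn-3-ol
Product: 12 6-{[2-(3-hydroxyhexa-1,4-diyn-1-yl)-3,5-dimethoxyphenyl]methyl}-4-methoxy-2H-pyran-2-one (racemic)
Conditions: 11 (1.5 equiv), PdCl2(PPh3)2 (5 mol %), CuI (10 mol %), Et3N, THF, degassed, 50 °C
Reagents that add atoms: none
Why: Sonogashira coupling of an aryl iodide with the terminal alkyne of a propargylic alcohol should proceed through zerovalent palladium formed in situ, with the internal methyl alkyne, the free hydroxyl and the pyranone as spectators.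

Step 8
Reactants: 12 6-{[2-(3-hydroxyhexa-1,4-diyn-1-yl)-3,5-dimethoxyphenyl]methyl}-4-methoxy-2H-pyran-2-one
Product: 13 6-{[3,5-dimethoxy-2-(3-oxohexa-1,4-diyn-1-yl)phenyl]methyl}-4-methoxy-2H-pyran-2-one
Conditions: activated MnO2 (15 equiv), CH2Cl2, 20 °C
Reagents that add atoms: none
Why: MnO2 oxidation of a doubly propargylic alcohol is fast under neutral conditions and should give the cross-conjugated diynone without touching the pyranone or the benzylic CH2.

Step 9
Reactants: 14 methyl acetoacetate
Product: 15 methyl 3-(trimethylsilyloxy)but-2-enoate (E/Z mixture, geometry irrelevant)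
Conditions: Me3SiCl (1.2 equiv), Et3N (1.3 equiv), hexane, 20 °C; filtration, distillation
Reagents that add atoms: chlorotrimethylsilane, C[Si](C)(C)Cl
Why: O-silylation of the enol of a β-keto ester with chlorotrimethylsilane and triethylamine is the standard silyl enol ether formation.

Step 10
Reactants: 15 methyl 3-(trimethylsilyloxy)but-2-enoate
Product: 17 1-methoxy-1,3-bis(trimethylsilyloxy)buta-1,3-diene (E/Z mixture, geometry irrelevant), via lithium dienolate 16 (not isolated)
Conditions: LiN(iPr)2 (1.1 equiv, commercial solution), THF, −78 °C; Me3SiCl (1.2 equiv), −78 → 0 °C; hexane filtration, distillation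
Reagents that add atoms: chlorotrimethylsilane, C[Si](C)(C)Cl
Why: Kinetic γ-deprotonation of the silyloxy crotonate gives the ester dienolate, whose O-silylation is the known route to this 1,3-bis(silyloxy)diene.

Step 11
Reactants: 13 6-{[3,5-dimethoxy-2-(3-oxohexa-1,4-diyn-1-yl)phenyl]methyl}-4-methoxy-2H-pyran-2-one; 17 1-methoxy-1,3-bis(trimethylsilyloxy)buta-1,3-diene
Product: 21 6-{[2-(7-hydroxy-5-methyl-4-oxo-4H-chromen-2-yl)-3,5-dimethoxyphenyl]methyl}-4-methoxy-2H-pyran-2-one, via cycloadduct 18 (not isolated), via dihydroxyaryl ynone 19 (not isolated), via enaminone 20 (not isolated)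
Conditions: 17 (1.5 equiv), toluene, 0 → 50 °C, no Lewis acid; then MeOH, Et2NH (3 equiv), 20 → 45 °C
Reagents that add atoms: none
Why: Proposed new method: the nucleophilic CH2 terminus of diene 17 should bond to the methyl-bearing β-carbon of 13 and the ketene acetal carbon to the α-carbon in an asynchronous [4+2] cycloaddition (bonds C5–C6 and C4a–C8a), after which methanolysis strips both silyl groups, the mixed ketal collapses with loss of methanol and the ring tautomerises to the 2,4-dihydroxy-6-methylphenyl ynone 19. The closest known reactions are the Diels–Alder aromatisation of 1-alkoxy-1,3-bis(silyloxy)butadienes with alkynoates and alkynones and the diethylamine-mediated cyclisation of 2-hydroxyaryl ynones to flavones; what is new is running both on one cross-conjugated diynone with site control. Ring A closes by the intermolecular [4+2] event followed by aromatisation, and ring C closes by net 6-endo-dig oxa-Michael addition of the C8a phenol to C2, routed through enaminone 20 so that the ring-forming event is an addition–elimination at the β-carbon and the 5-exo pathway to an aurone is shut out. No stereocentre survives, since the ketal carbon of 18 is racemic and is lost on aromatisation. Site selectivity rests on the aryl alkyne being shielded by the ortho-methoxy and ortho-benzylic substituents and deactivated by the donor ring B while the methyl alkyne is unhindered, and on the ketone of the aromatised product being a hydrogen-bonded, donor-substituted aryl ketone that no longer activates the remaining alkyne toward a second equivalent of diene.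

Step 12
Reactants: 21 6-{[2-(7-hydroxy-5-methyl-4-oxo-4H-chromen-2-yl)-3,5-dimethoxyphenyl]methyl}-4-methoxy-2H-pyran-2-one
Product: 22 6-{[3,5-dihydroxy-2-(7-hydroxy-5-methyl-4-oxo-4H-chromen-2-yl)phenyl]methyl}-4-hydroxy-2H-pyran-2-one (target, CNP0309284.0)
Conditions: BBr3 (10 equiv), CH2Cl2, −78 → 25 °C; then H2O, 0 °C
Reagents that add atoms: none
Why: BBr3 O-demethylation should cleave the two aryl methyl ethers through their Lewis acid adducts and the pyranone ether, a vinylogous methyl ester, by coordination at its C2 carbonyl followed by bromide attack on the methyl group.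

**Compound list**
1 | 3,5-dimethoxyphenylacetic acid | COc1cc(CC(=O)O)cc(OC)c1 | starting material
2 | 2-(2-iodo-3,5-dimethoxyphenyl)acetic acid | COc1cc(CC(=O)O)c(I)c(OC)c1 | intermediate
3 | 2-(2-iodo-3,5-dimethoxyphenyl)acetyl chloride | COc1cc(CC(=O)Cl)c(I)c(OC)c1 | intermediate
4 | 2,2,6-trimethyl-4H-1,3-dioxin-4-one | CC1=CC(=O)OC(C)(C)O1 | starting material
5 | lithium dienolate of 4 (lithium 2,2-dimethyl-6-methylidene-6H-1,3-dioxin-4-olate) | [Li]OC1=CC(=C)OC(C)(C)O1 | intermediate (not isolated)
6 | 6-[3-(2-iodo-3,5-dimethoxyphenyl)-2-oxopropyl]-2,2-dimethyl-4H-1,3-dioxin-4-one | COc1cc(CC(=O)CC2=CC(=O)OC(C)(C)O2)c(I)c(OC)c1 | intermediate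
7 | 6-(2-iodo-3,5-dimethoxyphenyl)-3,5-dioxohex-1-en-1-one (acylketene) | COc1cc(CC(=O)CC(=O)C=C=O)c(I)c(OC)c1 | intermediate (not isolated)
8 | 4-hydroxy-6-[(2-iodo-3,5-dimethoxyphenyl)methyl]-2H-pyran-2-one | COc1cc(Cc2cc(O)cc(=O)o2)c(I)c(OC)c1 | intermediate
9 | 6-[(2-iodo-3,5-dimethoxyphenyl)methyl]-4-methoxy-2H-pyran-2-one | COc1cc(Cc2cc(OC)cc(=O)o2)c(I)c(OC)c1 | intermediate
10 | but-2-ynal | CC#CC=O | starting material
11 | hexa-1,4-diyn-3-ol (racemic) | CC#CC(O)C#C | intermediate
12 | 6-{[2-(3-hydroxyhexa-1,4-diyn-1-yl)-3,5-dimethoxyphenyl]methyl}-4-methoxy-2H-pyran-2-one (racemic) | CC#CC(O)C#Cc1c(OC)cc(OC)cc1Cc1cc(OC)cc(=O)o1 | intermediate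
13 | 6-{[3,5-dimethoxy-2-(3-oxohexa-1,4-diyn-1-yl)phenyl]methyl}-4-methoxy-2H-pyran-2-one | CC#CC(=O)C#Cc1c(OC)cc(OC)cc1Cc1cc(OC)cc(=O)o1 | intermediate
14 | methyl acetoacetate | COC(=O)CC(C)=O | starting material
15 | methyl 3-(trimethylsilyloxy)but-2-enoate (E/Z mixture) | COC(=O)C=C(C)O[Si](C)(C)C | intermediate
16 | lithium dienolate of 15 (lithium 1-methoxy-3-(trimethylsilyloxy)buta-1,3-dien-1-olate) | COC(O[Li])=CC(=C)O[Si](C)(C)C | intermediate (not isolated)
17 | 1-methoxy-1,3-bis(trimethylsilyloxy)buta-1,3-diene (E/Z mixture) | COC(O[Si](C)(C)C)=CC(=C)O[Si](C)(C)C | intermediate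
18 | 6-{[2-(3-[6-methoxy-2-methyl-4,6-bis(trimethylsilyloxy)cyclohexa-1,4-dien-1-yl]-3-oxoprop-1-yn-1-yl)-3,5-dimethoxyphenyl]methyl}-4-methoxy-2H-pyran-2-one (racemic cycloadduct) | COC1(O[Si](C)(C)C)C=C(O[Si](C)(C)C)CC(C)=C1C(=O)C#Cc1c(OC)cc(OC)cc1Cc1cc(OC)cc(=O)o1 | intermediate (not isolated)
19 | 6-{[2-(3-(2,4-dihydroxy-6-methylphenyl)-3-oxoprop-1-yn-1-yl)-3,5-dimethoxyphenyl]methyl}-4-methoxy-2H-pyran-2-one | Cc1cc(O)cc(O)c1C(=O)C#Cc1c(OC)cc(OC)cc1Cc1cc(OC)cc(=O)o1 | intermediate (not isolated)
20 | 6-{[2-(1-(diethylamino)-3-(2,4-dihydroxy-6-methylphenyl)-3-oxoprop-1-en-1-yl)-3,5-dimethoxyphenyl]methyl}-4-methoxy-2H-pyran-2-one (enaminone, geometry irrelevant) | CCN(CC)C(=CC(=O)c1c(C)cc(O)cc1O)c1c(OC)cc(OC)cc1Cc1cc(OC)cc(=O)o1 | intermediate (not isolated)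
21 | 6-{[2-(7-hydroxy-5-methyl-4-oxo-4H-chromen-2-yl)-3,5-dimethoxyphenyl]methyl}-4-methoxy-2H-pyran-2-one | Cc1cc(O)cc2oc(-c3c(OC)cc(OC)cc3Cc3cc(OC)cc(=O)o3)cc(=O)c12 | intermediate
22 | 6-{[3,5-dihydroxy-2-(7-hydroxy-5-methyl-4-oxo-4H-chromen-2-yl)phenyl]methyl}-4-hydroxy-2H-pyran-2-one | Cc1cc(O)cc2oc(-c3c(O)cc(O)cc3Cc3cc(O)cc(=O)o3)cc(=O)c12 | target

**Step count and risks**
Total step count: 12. Longest linear sequence: 9 steps (steps 1, 2, 3, 4, 5, 7, 8, 11, 12 from 3,5-dimethoxyphenylacetic acid).

Most likely to fail: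

1. Step 11. The diene may add to the aryl-substituted alkyne or to both alkynes, or add 1,2 to the ketone. The ketal may aromatise with loss of the silyloxy group instead of the methoxy group, which would leave a C8a methyl ether that cannot close. The phenol may also close 5-exo. The fallback uses known chemistry only, sets out from aryl iodide 9 and returns at 21, with ring A bought instead of built. Sonogashira coupling of 9 with ethynyltrimethylsilane (PdCl2(PPh3)2, CuI, Et3N, THF, 50 °C) should give 6-{[3,5-dimethoxy-2-(trimethylsilylethynyl)phenyl]methyl}-4-methoxy-2H-pyran-2-one F1, and K2CO3 (cat) in MeOH at 0 °C the terminal alkyne 6-[(2-ethynyl-3,5-dimethoxyphenyl)methyl]-4-methoxy-2H-pyran-2-one F2. Commercial orsellinic acid (2,4-dihydroxy-6-methylbenzoic acid) is acetylated with acetic anhydride in pyridine to 2,4-diacetoxy-6-methylbenzoic acid F3 and converted with oxalyl chloride and catalytic DMF into 2,4-diacetoxy-6-methylbenzoyl chloride F4. Acyl Sonogashira coupling of F4 with F2 (PdCl2(PPh3)2, CuI, Et3N, THF, 20 °C) should give 1-(2,4-diacetoxy-6-methylphenyl)-3-{2,4-dimethoxy-6-[(4-methoxy-2-oxo-2H-pyran-6-yl)methyl]phenyl}prop-2-yn-1-one F5. Diethylamine in methanol at 20 → 45 °C then removes both acetates and closes ring C as in step 11 to give 21.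

2. Step 3. The dienolate may deprotonate the arylacetyl chloride to a ketene that dimerises or O-acylates, and double acylation is possible. The fallback sets out from acid 2 and returns at hydroxypyranone 8, replacing the dioxinone and acylketene sequence by an open-chain Claisen condensation and lactonisation. Acid 2 is activated with 1,1'-carbonyldiimidazole and treated with N,O-dimethylhydroxylamine hydrochloride in CH2Cl2 to give 2-(2-iodo-3,5-dimethoxyphenyl)-N-methoxy-N-methylacetamide F6. Methyl acetoacetate 14 is converted with LiN(iPr)2 (2.1 equiv, THF, 0 °C) into its dilithium dianion F7, which should be acylated at its terminal carbon by F6 at −78 → 0 °C to give methyl 6-(2-iodo-3,5-dimethoxyphenyl)-3,5-dioxohexanoate F8 after a dilute HCl quench. Heating F8 with DBU in toluene at 110 °C should lactonise it with loss of methanol to 8, bypassing 6 and 7.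

3. Step 12. Cleavage of one ether may be incomplete, most likely at the pyranone oxygen, and the hydroxypyranone may degrade on long exposure to a strong Lewis acid. The fallback sets out from 21 and returns at 22, splitting the deprotection into two mechanistically different events. Lithium iodide in pyridine at 110 °C should remove only the vinylogous ester methyl group by SN2 attack of iodide, giving 4-hydroxy-6-{[2-(7-hydroxy-5-methyl-4-oxo-4H-chromen-2-yl)-3,5-dimethoxyphenyl]methyl}-2H-pyran-2-one F9 after acidic work-up. The two aryl methyl ethers of F9 are then cleaved under a shorter BBr3 exposure (CH2Cl2, −78 → 0 °C, water quench) to give 22.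

Further compounds
F1 | step 11 | 6-{[3,5-dimethoxy-2-(trimethylsilylethynyl)phenyl]methyl}-4-methoxy-2H-pyran-2-one | C[Si](C)(C)C#Cc1c(OC)cc(OC)cc1Cc1cc(OC)cc(=O)o1
F2 | step 11 | 6-[(2-ethynyl-3,5-dimethoxyphenyl)methyl]-4-methoxy-2H-pyran-2-one | C#Cc1c(OC)cc(OC)cc1Cc1cc(OC)cc(=O)o1
F3 | step 11 | 2,4-diacetoxy-6-methylbenzoic acid | CC(=O)Oc1cc(C)c(C(=O)O)c(OC(C)=O)c1
F4 | step 11 | 2,4-diacetoxy-6-methylbenzoyl chloride | CC(=O)Oc1cc(C)c(C(=O)Cl)c(OC(C)=O)c1
F5 | step 11 | 1-(2,4-diacetoxy-6-methylphenyl)-3-{2,4-dimethoxy-6-[(4-methoxy-2-oxo-2H-pyran-6-yl)methyl]phenyl}prop-2-yn-1-one | CC(=O)Oc1cc(C)c(C(=O)C#Cc2c(OC)cc(OC)cc2Cc2cc(OC)cc(=O)o2)c(OC(C)=O)c1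
F6 | step 3 | 2-(2-iodo-3,5-dimethoxyphenyl)-N-methoxy-N-methylacetamide | COc1cc(CC(=O)N(C)OC)c(I)c(OC)c1
F7 | step 3 | dilithium dianion of methyl acetoacetate (dilithium 1-methoxybuta-1,3-diene-1,3-diolate) | C=C(O[Li])C=C(O[Li])OC
F8 | step 3 | methyl 6-(2-iodo-3,5-dimethoxyphenyl)-3,5-dioxohexanoate | COC(=O)CC(=O)CC(=O)Cc1cc(OC)cc(OC)c1I
F9 | step 12 | 4-hydroxy-6-{[2-(7-hydroxy-5-methyl-4-oxo-4H-chromen-2-yl)-3,5-dimethoxyphenyl]methyl}-2H-pyran-2-one | Cc1cc(O)cc2oc(-c3c(OC)cc(OC)cc3Cc3cc(O)cc(=O)o3)cc(=O)c12
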